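**Strategy.** Ring C of the flavan is cut at O1–C2 and C3–C4, because this pyran ring links the ring A phenol oxygen O1 and the benzylic carbon C4 through only two further carbons. One aminocatalytic oxa-Michael/aldol condensation of a ring A salicylaldehyde (O1 and C4) with a cinnamaldehyde (C2, C3, 2-aryl group) forms both bonds, closes ring C and sets C2; the surplus formyl carbon is removed afterwards. The precursor is a 4-benzyloxy-2-hydroxybenzaldehyde carrying at C5 the (1R)-1,3-diarylpropyl chain, whose stereocentre comes from an asymmetric rhodium-catalysed arylation of a 7-oxygenated coumarin; its single free phenol directs the formylation and the annulation.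

Key step: step 13

Remark on numbering: flavan (chroman) numbering is used for ring A and ring C (O1, C2, C3, C4, C4a to C8a).

Remark on the sense of induction: the (S)-catalyst in step 13 is chosen from the usual steric shielding model of the (E)-iminium ion and has not been checked against a reported assignment; the antipode is equally available should a model run demand it. The C2 descriptor is R in 18 and S in 19 and 20 only because the CIP rank of C3 changes; the geometry is the same.

Remark on protecting groups: the coumarin 7-oxygen (future O1) is carried as a methoxymethyl ether so that it alone can be freed before formylation. The distal aryl ring is attached by C(sp3)–C(sp2) coupling, so that no benzylic cation is ever formed next to the ortho-benzyloxy group of ring A.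

**Route**

Step 1
Reactants: 1 7-hydroxycoumarin
Product: 2 7-(methoxymethoxy)-2H-chromen-2-one
Conditions: MOMCl, K2CO3, acetone, 0 °C to rt
Reagents that add atoms: chloromethyl methyl ether, COCCl
Why: Williamson-type O-alkylation of the acidic 7-phenol gives an acetal that is inert to the later hydride, base and organometallic steps and is orthogonal to benzyl ethers.

Step 2
Reactants: 2 7-(methoxymethoxy)-2H-chromen-2-one; 3 4-(benzyloxy)phenylboronic acid
Product: 4 (4R)-4-[4-(benzyloxy)phenyl]-7-(methoxymethoxy)-3,4-dihydro-2H-chromen-2-one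
Conditions: Rh(acac)(C2H4)2 (3 mol %), (R)-SEGPHOS (3.3 mol %), 3 (5 equiv), dioxane/H2O 10:1, 60 °C
Reagents that add atoms: none
Why: Hayashi–Miyaura asymmetric 1,4-addition of an arylboronic acid to a coumarin, in which the aryl–rhodium species bound to (R)-SEGPHOS should insert the C3=C4 bond from the enantioface that gives 4R (the future side-chain stereocentre) before protonolysis releases the lactone.

Step 3
Reactants: 4 (4R)-4-[4-(benzyloxy)phenyl]-7-(methoxymethoxy)-3,4-dihydro-2H-chromen-2-one
Product: 5 2-[(1R)-1-[4-(benzyloxy)phenyl]-3-hydroxypropyl]-5-(methoxymethoxy)phenol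
Conditions: LiAlH4, THF, 0 °C to rt; aqueous work-up
Reagents that add atoms: none
Why: Hydride reduction of the lactone to the phenol–alcohol touches no bond at the stereocentre and leaves the acetal and the benzyl ether intact.

Step 4
Reactants: 5 2-[(1R)-1-[4-(benzyloxy)phenyl]-3-hydroxypropyl]-5-(methoxymethoxy)phenol
Product: 6 (3R)-3-[2-(benzyloxy)-4-(methoxymethoxy)phenyl]-3-[4-(benzyloxy)phenyl]propan-1-ol
Conditions: BnBr (1.1 equiv), K2CO3, acetone, reflux
Reagents that add atoms: benzyl bromide, BrCc1ccccc1
Why: Chemoselective Williamson etherification, since carbonate deprotonates only the phenol and not the primary alcohol, places the benzyl group on the oxygen ortho to the side chain (the future C7 hydroxyl).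

Step 5
Reactants: 6 (3R)-3-[2-(benzyloxy)-4-(methoxymethoxy)phenyl]-3-[4-(benzyloxy)phenyl]propan-1-ol
Product: 7 2-(benzyloxy)-1-[(1R)-1-[4-(benzyloxy)phenyl]-3-iodopropyl]-4-(methoxymethoxy)benzene
Conditions: I2, PPh3, imidazole, CH2Cl2, 0 °C to rt
Reagents that add atoms: iodine, II
Why: Appel-type iodination converts the primary alcohol into the iodide by SN2 displacement of the oxyphosphonium group under imidazole-buffered conditions that spare the acetal.

Step 6
Reactants: 8 4-bromo-3-methoxyphenol
Product: 9 4-(benzyloxy)-1-bromo-2-methoxybenzene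
Conditions: BnBr, K2CO3, DMF, rt
Reagents that add atoms: benzyl bromide, BrCc1ccccc1
Why: Williamson O-benzylation of the phenol proceeds without affecting the aryl bromide.

Step 7
Reactants: 7 2-(benzyloxy)-1-[(1R)-1-[4-(benzyloxy)phenyl]-3-iodopropyl]-4-(methoxymethoxy)benzene; 9 4-(benzyloxy)-1-bromo-2-methoxybenzene
Product: 11 2-(benzyloxy)-1-[(1R)-1-[4-(benzyloxy)phenyl]-3-[4-(benzyloxy)-2-methoxyphenyl]propyl]-4-(methoxymethoxy)benzene, via alkylzinc iodide 10 (not isolated)
Conditions: Zn dust, LiCl, THF, 40 °C; then 9 (1.3 equiv), Pd(OAc)2 (2 mol %), SPhos (4 mol %), THF, 50 °C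
Reagents that add atoms: none
Why: Negishi cross-coupling, in which LiCl-assisted zinc insertion into the primary C–I bond gives an alkylzinc iodide that couples with the electron-rich aryl bromide on zerovalent palladium bearing SPhos faster than β-hydride elimination, completes the 1,3-diarylpropyl chain without an ionic intermediate.

Step 8
Reactants: 11 2-(benzyloxy)-1-[(1R)-1-[4-(benzyloxy)phenyl]-3-[4-(benzyloxy)-2-methoxyphenyl]propyl]-4-(methoxymethoxy)benzene
Product: 12 3-(benzyloxy)-4-[(1R)-1-[4-(benzyloxy)phenyl]-3-[4-(benzyloxy)-2-methoxyphenyl]propyl]phenol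
Conditions: HCl (3 M aq.), MeOH/THF, 50 °C
Reagents that add atoms: none
Why: Acid-catalysed acetal exchange with methanol removes the methoxymethyl group as dimethoxymethane and frees the one phenol that becomes O1, while benzyl and methyl aryl ethers are stable to dilute acid.

Step 9
Reactants: 12 3-(benzyloxy)-4-[(1R)-1-[4-(benzyloxy)phenyl]-3-[4-(benzyloxy)-2-methoxyphenyl]propyl]phenol
Product: 13 4-(benzyloxy)-5-[(1R)-1-[4-(benzyloxy)phenyl]-3-[4-(benzyloxy)-2-methoxyphenyl]propyl]-2-hydroxybenzaldehyde
Conditions: MgCl2, Et3N, paraformaldehyde, MeCN, reflux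
Reagents that add atoms: formaldehyde (from paraformaldehyde), C=O
Why: Magnesium-mediated ortho-formylation (Casnati–Skattebøl) delivers formaldehyde from the magnesium phenoxide to an ortho carbon and a second formaldehyde oxidises the benzylic alkoxide, so only the ring with the free hydroxyl reacts, at the open site para to the benzyloxy group and not at the crowded site between the two oxygens.

Step 10
Reactants: 14 2,5-dihydroxybenzaldehyde
Product: 15 5-(benzyloxy)-2-hydroxybenzaldehyde
Conditions: BnBr (1.0 equiv), K2CO3 (1.0 equiv), acetone, rt to 50 °C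
Reagents that add atoms: benzyl bromide, BrCc1ccccc1
Why: Williamson O-benzylation with limiting reagents should select the 5-hydroxyl, because the 2-hydroxyl is held in a hydrogen bond to the formyl group and its phenoxide is the weaker nucleophile.

Step 11
Reactants: 15 5-(benzyloxy)-2-hydroxybenzaldehyde
Product: 16 5-(benzyloxy)-2-methoxybenzaldehyde
Conditions: MeI, K2CO3, DMF, rt
Reagents that add atoms: iodomethane, CI
Why: Williamson O-methylation of the remaining chelated phenol goes to completion in a dipolar aprotic solvent with excess iodomethane.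

Step 12
Reactants: 16 5-(benzyloxy)-2-methoxybenzaldehyde
Product: 17 (E)-3-[5-(benzyloxy)-2-methoxyphenyl]prop-2-enal
Conditions: Ph3P=CHCHO (1.2 equiv), toluene, 80 °C
Reagents that add atoms: (triphenylphosphoranylidene)acetaldehyde, O=CC=P(c1ccccc1)(c1ccccc1)c1ccccc1
Why: Wittig reaction with a stabilised formyl ylide gives the two-carbon homologated enal with E geometry under thermodynamic control.

Step 13
Reactants: 13 4-(benzyloxy)-5-[(1R)-1-[4-(benzyloxy)phenyl]-3-[4-(benzyloxy)-2-methoxyphenyl]propyl]-2-hydroxybenzaldehyde; 17 (E)-3-[5-(benzyloxy)-2-methoxyphenyl]prop-2-enal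
Product: 18 (2R)-7-(benzyloxy)-2-[5-(benzyloxy)-2-methoxyphenyl]-6-[(1R)-1-[4-(benzyloxy)phenyl]-3-[4-(benzyloxy)-2-methoxyphenyl]propyl]-2H-chromene-3-carbaldehyde
Conditions: (S)-2-[diphenyl(trimethylsilyloxy)methyl]pyrrolidine (20 mol %), 2-nitrobenzoic acid (20 mol %), 17 (1.5 equiv), 4 Å MS, toluene, 0 °C to rt
Reagents that add atoms: none
Why: The secondary amine condenses with 17 to an (E)-iminium ion, the phenol oxygen of 13 (O1) adds to its β-carbon (C2), and the enamine so formed attacks the neighbouring formyl carbon (C4), after which dehydration and hydrolysis release 18 and the catalyst. The closest known reaction type is the diarylprolinol silyl ether-catalysed domino oxa-Michael/aldol condensation of salicylaldehydes with cinnamaldehydes. Ring C closes in a 6-exo-trig (enolexo) aldol mode, the enamine carbon C3 attacking the exocyclic C=O. C2 is set under catalyst control, since the CPh2OSiMe3 group of the (S)-catalyst covers the Re face of the β-carbon of the s-trans iminium ion and the oxygen should arrive on the Si face, which corresponds to 2R in 18 and to 2S in the target; the side-chain centre is too remote to interfere. The step needs chemoselectivity for one phenol and one formyl group, which is secured because 13 has a single free hydroxyl placed ortho to its only aldehyde while all other phenols are benzyl ethers, and the irreversible dehydration drains the reversible oxa-Michael equilibrium.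

Step 14
Reactants: 18 (2R)-7-(benzyloxy)-2-[5-(benzyloxy)-2-methoxyphenyl]-6-[(1R)-1-[4-(benzyloxy)phenyl]-3-[4-(benzyloxy)-2-methoxyphenyl]propyl]-2H-chromene-3-carbaldehyde
Product: 19 (2S)-7-(benzyloxy)-2-[5-(benzyloxy)-2-methoxyphenyl]-6-[(1R)-1-[4-(benzyloxy)phenyl]-3-[4-(benzyloxy)-2-methoxyphenyl]propyl]-2H-chromene
Conditions: RhCl(PPh3)3 (1.1 equiv), toluene, 110 °C, argon, dark
Reagents that add atoms: none
Why: Tsuji–Wilkinson decarbonylation, in which monovalent rhodium inserts into the formyl C–H bond, extrudes CO and reductively eliminates C3–H, excises the extra carbon of the conjugated aldehyde without involving C2.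

Step 15
Reactants: 19 (2S)-7-(benzyloxy)-2-[5-(benzyloxy)-2-methoxyphenyl]-6-[(1R)-1-[4-(benzyloxy)phenyl]-3-[4-(benzyloxy)-2-methoxyphenyl]propyl]-2H-chromene
Product: 20 (2S)-2-(5-hydroxy-2-methoxyphenyl)-6-[(1R)-3-(4-hydroxy-2-methoxyphenyl)-1-(4-hydroxyphenyl)propyl]-3,4-dihydro-2H-chromen-7-ol
Conditions: H2 (1 atm), 10% Pd/C, EtOAc/MeOH 1:1, rt
Reagents that add atoms: none
Why: Heterogeneous catalytic hydrogenation saturates the styrene-type C3=C4 bond and hydrogenolyses the four benzyl ethers under neutral conditions, which leave both stereocentres untouched.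

**Compound list**

1 | 7-hydroxycoumarin (7-hydroxy-2H-chromen-2-one) | O=c1ccc2ccc(O)cc2o1 | starting material
2 | 7-(methoxymethoxy)-2H-chromen-2-one | COCOc1ccc2ccc(=O)oc2c1 | intermediate
3 | 4-(benzyloxy)phenylboronic acid | OB(O)c1ccc(OCc2ccccc2)cc1 | starting material
4 | (4R)-4-[4-(benzyloxy)phenyl]-7-(methoxymethoxy)-3,4-dihydro-2H-chromen-2-one | O=C1C[C@H](c2ccc(OCc3ccccc3)cc2)c2ccc(OCOC)cc2O1 | intermediate
5 | 2-[(1R)-1-[4-(benzyloxy)phenyl]-3-hydroxypropyl]-5-(methoxymethoxy)phenol | OCC[C@H](c1ccc(OCc2ccccc2)cc1)c1ccc(OCOC)cc1O | intermediate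
6 | (3R)-3-[2-(benzyloxy)-4-(methoxymethoxy)phenyl]-3-[4-(benzyloxy)phenyl]propan-1-ol | OCC[C@H](c1ccc(OCc2ccccc2)cc1)c1ccc(OCOC)cc1OCc1ccccc1 | intermediate
7 | 2-(benzyloxy)-1-[(1R)-1-[4-(benzyloxy)phenyl]-3-iodopropyl]-4-(methoxymethoxy)benzene | ICC[C@H](c1ccc(OCc2ccccc2)cc1)c1ccc(OCOC)cc1OCc1ccccc1 | intermediate
8 | 4-bromo-3-methoxyphenol | COc1cc(O)ccc1Br | starting material
9 | 4-(benzyloxy)-1-bromo-2-methoxybenzene | COc1cc(OCc2ccccc2)ccc1Br | intermediate
10 | [(3R)-3-[2-(benzyloxy)-4-(methoxymethoxy)phenyl]-3-[4-(benzyloxy)phenyl]propyl]zinc iodide | I[Zn]CC[C@H](c1ccc(OCc2ccccc2)cc1)c1ccc(OCOC)cc1OCc1ccccc1 | intermediate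
11 | 2-(benzyloxy)-1-[(1R)-1-[4-(benzyloxy)phenyl]-3-[4-(benzyloxy)-2-methoxyphenyl]propyl]-4-(methoxymethoxy)benzene | COc1cc(OCc2ccccc2)ccc1CC[C@H](c1ccc(OCc2ccccc2)cc1)c1ccc(OCOC)cc1OCc1ccccc1 | intermediate
12 | 3-(benzyloxy)-4-[(1R)-1-[4-(benzyloxy)phenyl]-3-[4-(benzyloxy)-2-methoxyphenyl]propyl]phenol | COc1cc(OCc2ccccc2)ccc1CC[C@H](c1ccc(OCc2ccccc2)cc1)c1ccc(O)cc1OCc1ccccc1 | intermediate
13 | 4-(benzyloxy)-5-[(1R)-1-[4-(benzyloxy)phenyl]-3-[4-(benzyloxy)-2-methoxyphenyl]propyl]-2-hydroxybenzaldehyde | COc1cc(OCc2ccccc2)ccc1CC[C@H](c1ccc(OCc2ccccc2)cc1)c1cc(C=O)c(O)cc1OCc1ccccc1 | intermediate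
14 | 2,5-dihydroxybenzaldehyde | O=Cc1cc(O)ccc1O | starting material
15 | 5-(benzyloxy)-2-hydroxybenzaldehyde | O=Cc1cc(OCc2ccccc2)ccc1O | intermediate
16 | 5-(benzyloxy)-2-methoxybenzaldehyde | COc1ccc(OCc2ccccc2)cc1C=O | intermediate
17 | (E)-3-[5-(benzyloxy)-2-methoxyphenyl]prop-2-enal | COc1ccc(OCc2ccccc2)cc1/C=C/C=O | intermediate
18 | (2R)-7-(benzyloxy)-2-[5-(benzyloxy)-2-methoxyphenyl]-6-[(1R)-1-[4-(benzyloxy)phenyl]-3-[4-(benzyloxy)-2-methoxyphenyl]propyl]-2H-chromene-3-carbaldehyde | COc1cc(OCc2ccccc2)ccc1CC[C@H](c1ccc(OCc2ccccc2)cc1)c1cc2c(cc1OCc1ccccc1)O[C@H](c1cc(OCc3ccccc3)ccc1OC)C(C=O)=C2 | intermediate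
19 | (2S)-7-(benzyloxy)-2-[5-(benzyloxy)-2-methoxyphenyl]-6-[(1R)-1-[4-(benzyloxy)phenyl]-3-[4-(benzyloxy)-2-methoxyphenyl]propyl]-2H-chromene | COc1cc(OCc2ccccc2)ccc1CC[C@H](c1ccc(OCc2ccccc2)cc1)c1cc2c(cc1OCc1ccccc1)O[C@H](c1cc(OCc3ccccc3)ccc1OC)C=C2 | intermediate
20 | (2S)-2-(5-hydroxy-2-methoxyphenyl)-6-[(1R)-3-(4-hydroxy-2-methoxyphenyl)-1-(4-hydroxyphenyl)propyl]-3,4-dihydro-2H-chromen-7-ol | COc1cc(O)ccc1CC[C@H](c1ccc(O)cc1)c1cc2c(cc1O)O[C@H](c1cc(O)ccc1OC)CC2 | target

**Totals.** Total step count: 15. Longest linear sequence: 11 steps (1, 2, 3, 4, 5, 7, 8, 9, 13, 14, 15).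

**Steps most likely to fail**

Step 13. The aldol closure onto the formyl group, which is deactivated by the para-benzyloxy substituent and flanked by a bulky ring, may be slow. The reversible oxa-Michael addition could then erode the facial selectivity at C2, or the conversion could stall. The fallback sets out from phenol 12 and enal 17 and comes back at 19. Heating 12 and 17 with PhB(OH)2 and catalytic AcOH in toluene with removal of water should give the 2-aryl-2H-chromene directly, without a formyl group. The path is ortho-selective C-hydroxyalkylation through a 1,3,2-benzodioxaborin, fragmentation to an ortho-quinone methide and oxa-6π electrocyclisation. This closure has no control at C2 and would deliver 19 together with the (2R)-epimer of 19 F1. Because the side-chain centre is fixed, the two are diastereomers, to be separated by preparative HPLC. Steps 9 and 14 then fall away.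

Step 14. At the temperature needed to extrude CO from a conjugated aldehyde, rhodium hydride species may move the double bond into the 4H-chromene position, or the configuration at C2 may be lost thermally; the conversion may also remain incomplete. The fallback sets out from 18 and comes back at 20. Hydrogenation of 18 over Pd/C (H2, EtOAc/MeOH, rt) would first saturate the enal double bond and cleave the benzyl ethers, giving (2S)-7-hydroxy-2-(5-hydroxy-2-methoxyphenyl)-6-[(1R)-3-(4-hydroxy-2-methoxyphenyl)-1-(4-hydroxyphenyl)propyl]-3,4-dihydro-2H-chromene-3-carbaldehyde F2 as a mixture at C3, a centre that is erased next. This aliphatic aldehyde should be decarbonylated by RhCl(PPh3)3 well below the temperature a conjugated one needs (dioxane, 60 to 80 °C), giving 20 directly.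

Step 15. On the palladium surface the C2–O bond of the chromene, which is both allylic and benzylic, may be hydrogenolysed before the double bond is saturated, opening ring C; the debenzylation may also stop short. The fallback sets out from 19 and comes back at 20. The C3=C4 bond is reduced with diimide (2-nitrobenzenesulfonyl hydrazide, Et3N, CH2Cl2, rt), which cannot cleave C–O bonds, to give (2S)-7-(benzyloxy)-2-[5-(benzyloxy)-2-methoxyphenyl]-6-[(1R)-1-[4-(benzyloxy)phenyl]-3-[4-(benzyloxy)-2-methoxyphenyl]propyl]-3,4-dihydro-2H-chromene F3. Once the C2–O bond is no longer allylic, the benzyl ethers of F3 are removed by transfer hydrogenolysis (Pd(OH)2/C, cyclohexa-1,4-diene, EtOH/EtOAc, rt) to give 20.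

**Further compounds**

F1 | step 13 | (2R)-7-(benzyloxy)-2-[5-(benzyloxy)-2-methoxyphenyl]-6-[(1R)-1-[4-(benzyloxy)phenyl]-3-[4-(benzyloxy)-2-methoxyphenyl]propyl]-2H-chromene (the (2R)-epimer of 19) | COc1cc(OCc2ccccc2)ccc1CC[C@H](c1ccc(OCc2ccccc2)cc1)c1cc2c(cc1OCc1ccccc1)O[C@@H](c1cc(OCc3ccccc3)ccc1OC)C=C2
F2 | step 14 | (2S)-7-hydroxy-2-(5-hydroxy-2-methoxyphenyl)-6-[(1R)-3-(4-hydroxy-2-methoxyphenyl)-1-(4-hydroxyphenyl)propyl]-3,4-dihydro-2H-chromene-3-carbaldehyde (mixture at C3) | COc1cc(O)ccc1CC[C@H](c1ccc(O)cc1)c1cc2c(cc1O)O[C@H](c1cc(O)ccc1OC)C(C=O)C2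
F3 | step 15 | (2S)-7-(benzyloxy)-2-[5-(benzyloxy)-2-methoxyphenyl]-6-[(1R)-1-[4-(benzyloxy)phenyl]-3-[4-(benzyloxy)-2-methoxyphenyl]propyl]-3,4-dihydro-2H-chromene | COc1cc(OCc2ccccc2)ccc1CC[C@H](c1ccc(OCc2ccccc2)cc1)c1cc2c(cc1OCc1ccccc1)O[C@H](c1cc(OCc3ccccc3)ccc1OC)CC2
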